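## Analysis of the target

The target is an aryl cyclohexenyl ketone in which the carbonyl carbon links A1 of a pentasubstituted benzene (ring A, with hydroxyl on A2 and A6, methoxyl on A3 and A4 and hydrogen on A5) to C1 of a cyclohexene that carries prenyl on C2, methyl on C3 (C3=C4 double bond) and phenyl on C6. The three stereocentres C6, C1 and C2 are contiguous and all S; the acyl group on C1 is trans to both the prenyl group on C2 and the phenyl group on C6, so prenyl and phenyl lie on the same face. C1 is alpha to the ketone and can epimerise, but trans to both neighbours is the arrangement expected at equilibrium, so only C2 and C6 have to be set irreversibly. Sensitive groups are the two trisubstituted alkenes (acid, electrophiles, oxidants) and the electron-rich ring with two free phenols, one of them para to a methoxyl. Any intermediate with a benzylic carbinol ortho to a free phenol is also fragile, because it can ionise to a quinone methide that the nearby alkenes could trap. The difficulty is threefold: the carbonyl carbon is crowded on both sides, two hydroxyls on ring A must be told apart from two methoxyls, and three contiguous stereocentres are needed. The strategy rests on the pattern of ring A, a carbon substituent on A1 between two oxygens (A2, A6) with two neighbouring methoxyls (A3, A4) and one hydrogen (A5) beyond, which is what results when the two-carbon unit of an ynol ether (A1, A2) takes up the four-carbon vinylketene unit (A6, A5, A4, A3) of 2,3-dimethoxycyclobutenone.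

## Retrosynthetic reasoning

34 back to 32. Only C–O and C–H bonds at the ketone carbon and at the phenols change. The ketone 34 is traced through its bis(methoxymethyl) ether 33 to the secondary alcohol 32. The carbonyl carbon is carried at the carbinol level because an acyl-substituted ynol ether would be neither stable nor nucleophilic enough for the ring-forming step. The oxidation is placed while both phenols are masked, because a free 2,6-dihydroxybenzylic alcohol can ionise and a free phenol para to a methoxyl is exposed to oxidants. Forward, a hindered benzylic alcohol must be oxidised and two phenols freed without touching the alkenes.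

32 back to 29. The acetal-protected alcohol 32 comes from the silyl ether 31, and 31 from the phenol 29 through the diphenol 30, by exchanging the aryl silyl ether and the free phenol for two methoxymethyl ethers. The exchange is needed because an aryl silyl ether is always cleaved before a hindered alkyl one, so the carbinol cannot be freed while the phenols stay silylated.

29 to 20 and 24 (key disconnection). Ring A is cut at A1–A6 and A2–A3. A1 and A2 with the side chain go to the silyloxyalkyne 20; A3 to A6 with both methoxyls go to the cyclobutenone 24. The bond A5–A6 is the C1–C4 bond of 24, broken and re-formed during the reaction. The cut is made here because no bond to an existing crowded arene has to be made, and the mechanism places every oxygen: the oxygen on A6 comes from the ketene carbonyl as a free phenol, and the oxygen on A2 comes from the alkyne as a silyl ether. The forward reaction must join a vinylketene and an ynol ether with one regiochemistry under neutral conditions.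

24 back to 21. The C4–H bond of 24 replaces a C–O bond: 24 comes from the acetate 23, the alcohol 22 and dimethyl squarate 21. The squarate already holds the four ring carbons and both methoxyls, so only one carbonyl has to be taken down to a methylene. The forward sequence must do this without shifting the double bond.

20 back to 14 and 15. The ynol C–O bond of 20 is made by oxidising the acetylide 18 to the ynolate 19 and silylating it on oxygen. The carbinol C–C bond is made by adding the acetylide 15 to the aldehyde 14 (alcohol 16, then silyl ether 17). This puts the future ketone carbon in place with a robust, poorly leaving protecting group and asks only for an aldehyde on the ring fragment.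

14 back to 9. The aldehyde 14 comes from the thioester 13 and the orthothioester 12. The methyl-bearing alkene of 12 comes from the enol triflate 11 of ketone 9, which means cutting the C3–CH3 bond. The ketone of 9 thus serves twice: it drives the construction of C1 and C2 and then becomes the C3=C4 alkene with its methyl group.

9 to 4, 5 and 6. The C1–acyl carbon bond and the C2–CH2 bond are cut together. Conjugate addition of the anion 7 of orthothioester 5 to enone 4 and alkylation of the enolate 8 with bromide 6 form both bonds. The phenyl-bearing centre of 4 directs the first bond anti, and the new substituent directs the second anti, which is the trans,trans relationship of the target.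

4 back to 1. The single controlling stereocentre is taken back through the enol silane 3 to the prochiral ketone 1. Enantiotopic deprotonation of 1 (enolate 2) makes the phenyl-bearing carbon stereogenic, and oxidation of 3 places the alkene next to it.

## Alternatives that were turned down

Alternative 1: the two exocyclic bonds at C1 and C2 (C1–acyl carbon and C2–CH2 of prenyl) are disconnected on the enone 4, with ring A brought in as a separate, preformed building block.
- Forward key step: the lithiated orthothioester 7 adds to the β-carbon of 4 and the enolate is alkylated by 6. This gives (2S,3R,4S)-4-phenyl-2-prenyl-3-[tris(methylsulfanyl)methyl]cyclohexan-1-one A1, which is the same compound as 9.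
- For: three components and both new stereocentres in one flask, set trans,trans by the phenyl group. The chosen route uses exactly this reaction as its third step, so on the cyclohexene half the two plans are equal.
- Against: ring A is left unsolved. It would have to come in as a metalated tetraoxygenated arene such as [2,6-bis(methoxymethoxy)-3,4-dimethoxyphenyl]lithium A2. This arene needs its own multistep synthesis and must add, at its most hindered position between two alkoxy groups, to the equally hindered aldehyde 14.
- Comparison: that union uses thoroughly known chemistry and needs fewer steps after 14, so Alternative 1 is the stronger plan on predictability and step count. The chosen strategy offers in its place a ring A whose whole oxygen pattern is created regiospecifically from two small fragments, with the two hydroxyls already differentiated and no bond formed between two crowded centres. The aryllithium union is kept as the fallback for the key step.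

Alternative 2: the ring bonds C1–C6 and C2=C3 (target numbering) are disconnected in a Robinson-type annulation around an aroyl group that already carries ring A.
- Forward key step: 3-[2,6-bis(methoxymethoxy)-3,4-dimethoxyphenyl]-3-oxopropanal A4 adds under chiral amine catalysis through its central carbon to the β-carbon of (E)-1-phenylpent-1-en-3-one A5. The ethyl ketone then condenses with the formyl group to give (4S,5S)-4-[2,6-bis(methoxymethoxy)-3,4-dimethoxybenzoyl]-2-methyl-5-phenylcyclohex-2-en-1-one A3.
- For: catalytic enantiocontrol instead of a stoichiometric chiral base, a convergent ring synthesis, ring A present from the start, and the acyl/phenyl trans relationship set under equilibrium. On these points it is stronger than the chosen route.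
- Against: A3 lacks the prenyl group and has its double bond and an extra ketone in the wrong places. Prenyl would have to be added at C2 by a copper-mediated conjugate addition of a prenyl nucleophile, which is prone to 1,2-addition and to bond formation through its tertiary end. The C1–H of A3 is alpha to the aroyl group and gamma to the enone, so it is acidic enough to be removed, which threatens both the addition and the stereocentre. The ring ketone must then be removed through an enol derivative, and A4 presupposes acylation of the crowded arene.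
- Comparison: the chosen strategy sets the prenyl-bearing centre by enolate alkylation with the allylic bromide 6, keeps C1 non-acidic until the last two steps, and never acylates ring A.

Alternative 3: the A1–carbonyl bond is disconnected together with the A6–O bond, so that the ketone and its ortho hydroxyl come from a carboxylic acid and an aryne.
- Forward key step: a fluoride source liberates 3,4,5-trimethoxybenzyne A9 from 3,4,5-trimethoxy-2-(trimethylsilyl)phenyl trifluoromethanesulfonate A8 in the presence of (1S,2S,6S)-3-methyl-6-phenyl-2-prenylcyclohex-3-ene-1-carboxylic acid A7. The carboxylate oxygen adds to the aryne carbon remote from the methoxyl, and the resulting aryl anion takes over the acyl group from oxygen. This gives (6-hydroxy-2,3,4-trimethoxyphenyl)[(1S,2S,6S)-3-methyl-6-phenyl-2-prenylcyclohex-3-en-1-yl]methanone A6.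
- For: the most convergent plan, no protecting groups, the ketone formed at the right oxidation level, regiochemistry guided by the methoxyl next to the aryne, and one step left after the key step. In step count after the cyclohexene is made it is clearly stronger than the chosen route.
- Against: with carboxylic acids the aryl anion is usually protonated faster than it attacks the ester, so plain O-arylation competes. The acyl shift must occur at a carbonyl flanked by two substituted ring carbons, and the alpha stereocentre is exposed to a carbanion and to basic fluoride at elevated temperature. The last step must cleave one of three methoxyls of A6 with a strong Lewis acid beside two acid-sensitive alkenes.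
- Comparison: the chosen strategy differentiates the four oxygens by construction (two methoxyls from the squarate, one hydroxyl free, one silylated), cleaves no aryl methyl ether, and forms ring A under neutral thermal conditions.

Key step: step 14

## Remarks on the chemistry (assumptions)

- Prenyl stands for 3-methylbut-2-en-1-yl in all names.
- The carbinol carbon formed in step 8 is carried as a mixture of both epimers up to 32, because it becomes the ketone carbon in step 17.
- The (R,R)-configured amide is assumed, by analogy with other 4-substituted cyclohexanones, to give the (S)-enol ether 3; should the sense be opposite, the (S,S)-amide is used.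

## Route

Step 1
Reactants: 1 4-phenylcyclohexan-1-one
Product: 3 (S)-trimethyl[(4-phenylcyclohex-1-en-1-yl)oxy]silane, via lithium enolate 2 (not isolated)
Conditions: (R,R)-bis(1-phenylethyl)amine·HCl, n-BuLi (2 equiv), THF, −78 °C; Me3SiCl, then 1, −100 → −78 °C (internal quench)
Reagents that add atoms: chlorotrimethylsilane, C[Si](C)(C)Cl
Why: Asymmetric desymmetrisation of a prochiral ketone by enantiotopic deprotonation with the lithium amide of (R,R)-bis(1-phenylethyl)amine and immediate O-silylation; the amide distinguishes the two axial alpha protons and so makes the phenyl-bearing carbon (C6 of the target) stereogenic. The enantiomeric purity can be raised later by recrystallisation of a crystalline intermediate.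

Step 2
Reactants: 3 (S)-trimethyl[(4-phenylcyclohex-1-en-1-yl)oxy]silane
Product: 4 (S)-4-phenylcyclohex-2-en-1-one
Conditions: Pd(OAc)2 (10 mol%), O2 (1 atm), DMSO, 25 °C
Reagents that add atoms: none
Why: Saegusa–Ito oxidation: the divalent palladium enolate formed from the enol silane undergoes β-hydride elimination on the side of the enol double bond, so the alkene is placed next to the stereocentre, which is not touched under these neutral conditions.

Step 3
Reactants: 4 (S)-4-phenylcyclohex-2-en-1-one; 5 tris(methylsulfanyl)methane; 6 1-bromo-3-methylbut-2-ene (prenyl bromide)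
Product: 9 (2S,3R,4S)-4-phenyl-2-prenyl-3-[tris(methylsulfanyl)methyl]cyclohexan-1-one, via tris(methylsulfanyl)methyllithium 7 (not isolated), via lithium enolate 8 (not isolated)
Conditions: 5, n-BuLi, THF, −78 °C; 4, −78 °C; then 6, HMPA, −78 → −20 °C
Reagents that add atoms: none
Why: Three-component conjugate addition–enolate alkylation: the soft, hindered orthothioester anion adds 1,4 and anti to the neighbouring phenyl group, and the regiodefined enolate is alkylated by the allylic bromide anti to the new bulky substituent. Both new stereocentres (C1 and C2 of the target) are thus set trans,trans to C6 by substrate control.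

Step 4
Reactants: 9 (2S,3R,4S)-4-phenyl-2-prenyl-3-[tris(methylsulfanyl)methyl]cyclohexan-1-one
Product: 11 (4S,5R,6S)-4-phenyl-6-prenyl-5-[tris(methylsulfanyl)methyl]cyclohex-1-en-1-yl trifluoromethanesulfonate, via potassium enolate 10 (not isolated)
Conditions: KN(SiMe3)2, THF, −78 °C; PhNTf2, −78 → 0 °C
Reagents that add atoms: N-phenylbis(trifluoromethanesulfonimide), O=S(=O)(N(c1ccccc1)S(=O)(=O)C(F)(F)F)C(F)(F)F
Why: Kinetic deprotonation by a hindered amide base occurs at the unsubstituted alpha methylene and not at the tertiary carbon bearing prenyl; O-triflation fixes the double bond where the C3=C4 alkene of the target lies.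

Step 5
Reactants: 11 (4S,5R,6S)-4-phenyl-6-prenyl-5-[tris(methylsulfanyl)methyl]cyclohex-1-en-1-yl trifluoromethanesulfonate
Product: 12 [(1S,2S,6S)-3-methyl-6-phenyl-2-prenylcyclohex-3-en-1-yl]tris(methylsulfanyl)methane
Conditions: MeLi, CuI (Me2CuLi, 3 equiv), THF, −20 → 0 °C
Reagents that add atoms: methyllithium, C[Li]
Why: Coupling of an enol triflate with lithium dimethylcuprate replaces the triflate by methyl without moving the double bond; the orthothioester and the prenyl alkene are inert to the cuprate.

Step 6
Reactants: 12 [(1S,2S,6S)-3-methyl-6-phenyl-2-prenylcyclohex-3-en-1-yl]tris(methylsulfanyl)methane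
Product: 13 S-methyl (1S,2S,6S)-3-methyl-6-phenyl-2-prenylcyclohex-3-ene-1-carbothioate
Conditions: HgCl2 (2 equiv), CaCO3, MeCN/H2O (4:1), 25 °C
Reagents that add atoms: water, O
Why: Thiophilic hydrolysis of an orthothioester: HgCl2 ionises one C–S bond, water adds to the sulfur-stabilised cation and a second thiolate is lost, giving the thioester. The buffered, weakly electrophilic HgCl2 should leave both trisubstituted alkenes alone.

Step 7
Reactants: 13 S-methyl (1S,2S,6S)-3-methyl-6-phenyl-2-prenylcyclohex-3-ene-1-carbothioate
Product: 14 (1S,2S,6S)-3-methyl-6-phenyl-2-prenylcyclohex-3-ene-1-carbaldehyde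
Conditions: i-Bu2AlH (1.1 equiv), CH2Cl2, −78 °C; aq. potassium sodium tartrate (KNaC4H4O6)
Reagents that add atoms: none
Why: Partial reduction of a thioester: the tetrahedral aluminium hemithioacetal persists at −78 °C and releases the aldehyde on work-up. C1 keeps its more stable configuration trans to both neighbours.

Step 8
Reactants: 14 (1S,2S,6S)-3-methyl-6-phenyl-2-prenylcyclohex-3-ene-1-carbaldehyde; 15 ethynylmagnesium bromide
Product: 16 1-[(1S,2S,6S)-3-methyl-6-phenyl-2-prenylcyclohex-3-en-1-yl]prop-2-yn-1-ol (both carbinol epimers)
Conditions: 15 (0.5 M in THF), THF, −78 → 0 °C; aq. NH4Cl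
Reagents that add atoms: none
Why: Grignard addition of an acetylide to the aldehyde; the new carbinol centre is formed without control, which does not matter because it is oxidised in step 17.

Step 9
Reactants: 16 1-[(1S,2S,6S)-3-methyl-6-phenyl-2-prenylcyclohex-3-en-1-yl]prop-2-yn-1-ol
Product: 17 tert-butyl(dimethyl){1-[(1S,2S,6S)-3-methyl-6-phenyl-2-prenylcyclohex-3-en-1-yl]prop-2-yn-1-yloxy}silane
Conditions: t-BuMe2SiOTf, 2,6-lutidine, CH2Cl2, −78 → 0 °C
Reagents that add atoms: tert-butyldimethylsilyl trifluoromethanesulfonate, CC(C)(C)[Si](C)(C)OS(=O)(=O)C(F)(F)F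
Why: Silylation of a hindered secondary propargylic alcohol with a silyl triflate; the silyl ether is a poor leaving group and is stable to n-BuLi and to heat.

Step 10
Reactants: 17 tert-butyl(dimethyl){1-[(1S,2S,6S)-3-methyl-6-phenyl-2-prenylcyclohex-3-en-1-yl]prop-2-yn-1-yloxy}silane
Product: 20 tert-butyl(dimethyl){1-[(1S,2S,6S)-3-methyl-6-phenyl-2-prenylcyclohex-3-en-1-yl]-3-(triisopropylsilyloxy)prop-2-yn-1-yloxy}silane, via lithium acetylide 18 (not isolated), via lithium ynolate 19 (not isolated)
Conditions: n-BuLi, THF, −78 °C; LiOOt-Bu (from t-BuOOH and LiN(SiMe3)2), −78 → 0 °C; i-Pr3SiOTf, −78 → 0 °C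
Reagents that add atoms: tert-butyl hydroperoxide, CC(C)(C)OO; triisopropylsilyl trifluoromethanesulfonate, CC(C)[Si](OS(=O)(=O)C(F)(F)F)(C(C)C)C(C)C
Why: Electrophilic oxygen transfer from lithium tert-butyl peroxide to the lithium acetylide gives the lithium ynolate, which the bulky silyl triflate captures on oxygen. This is a known way from terminal alkynes to triisopropylsilyl ynol ethers, applied here to a propargylic silyl ether.

Step 11
Reactants: 21 dimethyl squarate (3,4-dimethoxycyclobut-3-ene-1,2-dione)
Product: 22 4-hydroxy-2,3-dimethoxycyclobut-2-en-1-one (racemic)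
Conditions: LiAlH(Ot-Bu)3 (1.05 equiv), THF, −78 → −20 °C; aq. NH4Cl
Reagents that add atoms: none
Why: Mono-1,2-reduction of a squarate diester by a bulky, mild hydride, a known entry to 4-hydroxy-2,3-dialkoxycyclobutenones; low temperature and one equivalent prevent a second reduction.

Step 12
Reactants: 22 4-hydroxy-2,3-dimethoxycyclobut-2-en-1-one
Product: 23 2,3-dimethoxy-4-oxocyclobut-2-en-1-yl acetate (racemic)
Conditions: Ac2O, pyridine, DMAP (cat.), CH2Cl2, 0 °C
Reagents that add atoms: acetic anhydride, CC(=O)OC(C)=O
Why: Acylation under basic conditions turns the hydroxyl into a group that can be expelled reductively, and avoids the acid that would rearrange this compound to a cyclobutenedione.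

Step 13
Reactants: 23 2,3-dimethoxy-4-oxocyclobut-2-en-1-yl acetate
Product: 24 2,3-dimethoxycyclobut-2-en-1-one
Conditions: SmI2 (2.2 equiv), THF/MeOH, −78 °C
Reagents that add atoms: none
Why: Reductive cleavage of an α-acyloxy ketone by samarium diiodide (divalent samarium): two single-electron transfers expel acetate and methanol protonates the resulting samarium dienolate. Protonation at the unsubstituted ring carbon is expected because it is the less hindered terminus and keeps the fully substituted, donor–acceptor-stabilised alkene.

Step 14
Reactants: 20 tert-butyl(dimethyl){1-[(1S,2S,6S)-3-methyl-6-phenyl-2-prenylcyclohex-3-en-1-yl]-3-(triisopropylsilyloxy)prop-2-yn-1-yloxy}silane; 24 2,3-dimethoxycyclobut-2-en-1-one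
Product: 29 2-{(tert-butyldimethylsilyloxy)[(1S,2S,6S)-3-methyl-6-phenyl-2-prenylcyclohex-3-en-1-yl]methyl}-4,5-dimethoxy-3-(triisopropylsilyloxy)phenol, via vinylketene 25 (not isolated), via vinylcyclobutenone 26 (not isolated), via dienylketene 27 (not isolated), via cyclohexadienone 28 (not isolated)
Conditions: 24 (1.5 equiv), PhMe (0.5 M), 80 → 120 °C, sealed tube, Ar
Reagents that add atoms: none
Why: Heating opens 24 by four-electron conrotatory electrocyclic cleavage of its C1–C4 bond to the methoxy(vinyl)ketene 25, whose ketene carbonyl carbon is attacked by the nucleophilic, side-chain-bearing carbon of the ynol ether 20; stepwise polar [2+2] closure gives the vinylcyclobutenone 26 and forms the A1–A6 and A2–A3 bonds. A second four-electron opening of 26 gives the dienylketene 27, in which the methoxyl on the breaking sp3 carbon should rotate outward as donor groups do, so that the vinyl group turns inward as the next event requires. Ring A is then closed by thermal six-electron disrotatory electrocyclisation of 27, which joins the ketene carbon (A6) to the terminal CH2 (A5), and the cyclohexadienone 28 tautomerises to the phenol. The closest known reaction type is the Danheiser benzannulation of cyclobutenones with trialkylsilyloxyalkynes to resorcinol monosilyl ethers; a 2,3-dialkoxycyclobutenone without a C4 substituent and a branched propargylic silyl ether on the alkyne are untested variations of it. No stereocentre is created (the quaternary carbon of 26 is lost again) and the three ring stereocentres are remote from all bond changes. The selectivity needed is the regiochemistry of the ketene–alkyne union, and it is secured by the polarisation of the ynol ether: its oxygen makes the carbon that carries the carbinol the nucleophile, so the side chain lands between the new hydroxyl (A6) and the silyloxy carbon (A2) with both methoxyls beyond. The conditions are neutral, so the prenyl group, the ring alkene and both silyl ethers should survive.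

Step 15
Reactants: 29 2-{(tert-butyldimethylsilyloxy)[(1S,2S,6S)-3-methyl-6-phenyl-2-prenylcyclohex-3-en-1-yl]methyl}-4,5-dimethoxy-3-(triisopropylsilyloxy)phenol
Product: 31 {[2,6-bis(methoxymethoxy)-3,4-dimethoxyphenyl][(1S,2S,6S)-3-methyl-6-phenyl-2-prenylcyclohex-3-en-1-yl]methoxy}(tert-butyl)dimethylsilane, via diphenol 30 (not isolated)
Conditions: Bu4NF (2 equiv), THF, 0 °C; then i-Pr2NEt, MeOCH2Cl (excess), 0 → 25 °C
Reagents that add atoms: chloromethyl methyl ether, COCCl
Why: Fluoride cleaves the aryl silyl ether far faster than the hindered secondary alkyl silyl ether, and both phenols are then alkylated by the chloromethyl ether. Masking both phenols removes the ortho-hydroxybenzylic relationship that could give quinone methides and shields the electron-rich ring from the oxidant of step 17.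

Step 16
Reactants: 31 {[2,6-bis(methoxymethoxy)-3,4-dimethoxyphenyl][(1S,2S,6S)-3-methyl-6-phenyl-2-prenylcyclohex-3-en-1-yl]methoxy}(tert-butyl)dimethylsilane
Product: 32 [2,6-bis(methoxymethoxy)-3,4-dimethoxyphenyl][(1S,2S,6S)-3-methyl-6-phenyl-2-prenylcyclohex-3-en-1-yl]methanol (both carbinol epimers)
Conditions: Bu4NF (3 equiv), THF, 50 °C
Reagents that add atoms: none
Why: Fluoride-mediated cleavage of the remaining alkyl silyl ether at higher temperature; the acetal-protected phenols and both alkenes are inert to fluoride, and no centre is epimerisable at this stage.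

Step 17
Reactants: 32 [2,6-bis(methoxymethoxy)-3,4-dimethoxyphenyl][(1S,2S,6S)-3-methyl-6-phenyl-2-prenylcyclohex-3-en-1-yl]methanol
Product: 33 [2,6-bis(methoxymethoxy)-3,4-dimethoxyphenyl][(1S,2S,6S)-3-methyl-6-phenyl-2-prenylcyclohex-3-en-1-yl]methanone
Conditions: Dess–Martin periodinane, NaHCO3, CH2Cl2, 0 → 25 °C
Reagents that add atoms: none
Why: Dess–Martin oxidation of a hindered secondary alcohol does not depend on benzylic activation and tolerates alkenes and acetals; both carbinol epimers converge on one ketone, and C1 keeps the preferred configuration trans to both neighbours.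

Step 18
Reactants: 33 [2,6-bis(methoxymethoxy)-3,4-dimethoxyphenyl][(1S,2S,6S)-3-methyl-6-phenyl-2-prenylcyclohex-3-en-1-yl]methanone
Product: 34 (2,6-dihydroxy-3,4-dimethoxyphenyl)[(1S,2S,6S)-3-methyl-2-(3-methylbut-2-en-1-yl)-6-phenylcyclohex-3-en-1-yl]methanone
Conditions: HCl (2 M aq.), MeOH, 25 → 40 °C
Reagents that add atoms: none
Why: Acid-catalysed acetal exchange with methanol removes both methoxymethyl groups from the ortho-acyl phenols under mild conditions; the ketone deactivates the ring, and the isolated trisubstituted alkenes should survive dilute acid at this temperature.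

## Compound list

1 | 4-phenylcyclohexan-1-one | O=C1CCC(c2ccccc2)CC1 | starting material
2 | lithium (S)-4-phenylcyclohex-1-en-1-olate (formed in the flask) | [Li]OC1=CC[C@@H](c2ccccc2)CC1 | intermediate
3 | (S)-trimethyl[(4-phenylcyclohex-1-en-1-yl)oxy]silane | C[Si](C)(C)OC1=CC[C@@H](c2ccccc2)CC1 | intermediate
4 | (S)-4-phenylcyclohex-2-en-1-one | O=C1C=C[C@@H](c2ccccc2)CC1 | intermediate
5 | tris(methylsulfanyl)methane | CSC(SC)SC | starting material
6 | 1-bromo-3-methylbut-2-ene (prenyl bromide) | CC(C)=CCBr | starting material
7 | tris(methylsulfanyl)methyllithium (formed in the flask) | [Li]C(SC)(SC)SC | intermediate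
8 | lithium (3R,4S)-4-phenyl-3-[tris(methylsulfanyl)methyl]cyclohex-1-en-1-olate (formed in the flask) | [Li]OC1=C[C@H](C(SC)(SC)SC)[C@@H](c2ccccc2)CC1 | intermediate
9 | (2S,3R,4S)-4-phenyl-2-prenyl-3-[tris(methylsulfanyl)methyl]cyclohexan-1-one | CSC(SC)(SC)[C@H]1[C@H](CC=C(C)C)C(=O)CC[C@@H]1c1ccccc1 | intermediate
10 | potassium (4S,5R,6S)-4-phenyl-6-prenyl-5-[tris(methylsulfanyl)methyl]cyclohex-1-en-1-olate (formed in the flask) | CSC(SC)(SC)[C@H]1[C@H](CC=C(C)C)C(O[K])=CC[C@@H]1c1ccccc1 | intermediate
11 | (4S,5R,6S)-4-phenyl-6-prenyl-5-[tris(methylsulfanyl)methyl]cyclohex-1-en-1-yl trifluoromethanesulfonate | CSC(SC)(SC)[C@H]1[C@H](CC=C(C)C)C(OS(=O)(=O)C(F)(F)F)=CC[C@@H]1c1ccccc1 | intermediate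
12 | [(1S,2S,6S)-3-methyl-6-phenyl-2-prenylcyclohex-3-en-1-yl]tris(methylsulfanyl)methane | CSC(SC)(SC)[C@H]1[C@H](CC=C(C)C)C(C)=CC[C@@H]1c1ccccc1 | intermediate
13 | S-methyl (1S,2S,6S)-3-methyl-6-phenyl-2-prenylcyclohex-3-ene-1-carbothioate | CSC(=O)[C@H]1[C@H](CC=C(C)C)C(C)=CC[C@@H]1c1ccccc1 | intermediate
14 | (1S,2S,6S)-3-methyl-6-phenyl-2-prenylcyclohex-3-ene-1-carbaldehyde | O=C[C@H]1[C@H](CC=C(C)C)C(C)=CC[C@@H]1c1ccccc1 | intermediate
15 | ethynylmagnesium bromide | C#C[Mg]Br | starting material
16 | 1-[(1S,2S,6S)-3-methyl-6-phenyl-2-prenylcyclohex-3-en-1-yl]prop-2-yn-1-ol (both carbinol epimers) | C#CC(O)[C@H]1[C@H](CC=C(C)C)C(C)=CC[C@@H]1c1ccccc1 | intermediate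
17 | tert-butyl(dimethyl){1-[(1S,2S,6S)-3-methyl-6-phenyl-2-prenylcyclohex-3-en-1-yl]prop-2-yn-1-yloxy}silane (carbinol epimers) | C#CC(O[Si](C)(C)C(C)(C)C)[C@H]1[C@H](CC=C(C)C)C(C)=CC[C@@H]1c1ccccc1 | intermediate
18 | lithium acetylide of 17 (formed in the flask) | [Li]C#CC(O[Si](C)(C)C(C)(C)C)[C@H]1[C@H](CC=C(C)C)C(C)=CC[C@@H]1c1ccccc1 | intermediate
19 | lithium 3-(tert-butyldimethylsilyloxy)-3-[(1S,2S,6S)-3-methyl-6-phenyl-2-prenylcyclohex-3-en-1-yl]prop-1-yn-1-olate (formed in the flask) | [Li]OC#CC(O[Si](C)(C)C(C)(C)C)[C@H]1[C@H](CC=C(C)C)C(C)=CC[C@@H]1c1ccccc1 | intermediate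
20 | tert-butyl(dimethyl){1-[(1S,2S,6S)-3-methyl-6-phenyl-2-prenylcyclohex-3-en-1-yl]-3-(triisopropylsilyloxy)prop-2-yn-1-yloxy}silane (carbinol epimers) | CC(C)[Si](OC#CC(O[Si](C)(C)C(C)(C)C)[C@H]1[C@H](CC=C(C)C)C(C)=CC[C@@H]1c1ccccc1)(C(C)C)C(C)C | intermediate
21 | dimethyl squarate (3,4-dimethoxycyclobut-3-ene-1,2-dione) | COC1=C(OC)C(=O)C1=O | starting material
22 | 4-hydroxy-2,3-dimethoxycyclobut-2-en-1-one (racemic) | COC1=C(OC)C(=O)C1O | intermediate
23 | 2,3-dimethoxy-4-oxocyclobut-2-en-1-yl acetate (racemic) | COC1=C(OC)C(=O)C1OC(C)=O | intermediate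
24 | 2,3-dimethoxycyclobut-2-en-1-one | COC1=C(OC)C(=O)C1 | intermediate
25 | 2,3-dimethoxybuta-1,3-dien-1-one (formed in the flask) | COC(=C=O)C(OC)=C | intermediate
26 | 2-{(tert-butyldimethylsilyloxy)[(1S,2S,6S)-3-methyl-6-phenyl-2-prenylcyclohex-3-en-1-yl]methyl}-4-methoxy-4-(1-methoxyethenyl)-3-(triisopropylsilyloxy)cyclobut-2-en-1-one (formed in the flask; mixture at the ring and carbinol carbons) | C=C(OC)C1(OC)C(=O)C(=C1O[Si](C(C)C)(C(C)C)C(C)C)C(O[Si](C)(C)C(C)(C)C)[C@H]1[C@H](CC=C(C)C)C(C)=CC[C@@H]1c1ccccc1 | intermediate
27 | (3Z)-2-{(tert-butyldimethylsilyloxy)[(1S,2S,6S)-3-methyl-6-phenyl-2-prenylcyclohex-3-en-1-yl]methyl}-4,5-dimethoxy-3-(triisopropylsilyloxy)hexa-1,3,5-trien-1-one (formed in the flask) | C=C(OC)/C(OC)=C(O[Si](C(C)C)(C(C)C)C(C)C)\C(=C=O)C(O[Si](C)(C)C(C)(C)C)[C@H]1[C@H](CC=C(C)C)C(C)=CC[C@@H]1c1ccccc1 | intermediate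
28 | 2-{(tert-butyldimethylsilyloxy)[(1S,2S,6S)-3-methyl-6-phenyl-2-prenylcyclohex-3-en-1-yl]methyl}-4,5-dimethoxy-3-(triisopropylsilyloxy)cyclohexa-2,4-dien-1-one (formed in the flask) | O=C1CC(OC)=C(OC)C(O[Si](C(C)C)(C(C)C)C(C)C)=C1C(O[Si](C)(C)C(C)(C)C)[C@H]2[C@H](CC=C(C)C)C(C)=CC[C@@H]2c2ccccc2 | intermediate
29 | 2-{(tert-butyldimethylsilyloxy)[(1S,2S,6S)-3-methyl-6-phenyl-2-prenylcyclohex-3-en-1-yl]methyl}-4,5-dimethoxy-3-(triisopropylsilyloxy)phenol (carbinol epimers) | COc1cc(O)c(C(O[Si](C)(C)C(C)(C)C)[C@H]2[C@H](CC=C(C)C)C(C)=CC[C@@H]2c2ccccc2)c(O[Si](C(C)C)(C(C)C)C(C)C)c1OC | intermediate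
30 | 2-{(tert-butyldimethylsilyloxy)[(1S,2S,6S)-3-methyl-6-phenyl-2-prenylcyclohex-3-en-1-yl]methyl}-4,5-dimethoxybenzene-1,3-diol (formed in the flask) | COc1cc(O)c(C(O[Si](C)(C)C(C)(C)C)[C@H]2[C@H](CC=C(C)C)C(C)=CC[C@@H]2c2ccccc2)c(O)c1OC | intermediate
31 | {[2,6-bis(methoxymethoxy)-3,4-dimethoxyphenyl][(1S,2S,6S)-3-methyl-6-phenyl-2-prenylcyclohex-3-en-1-yl]methoxy}(tert-butyl)dimethylsilane (carbinol epimers) | COCOc1cc(OC)c(OC)c(OCOC)c1C(O[Si](C)(C)C(C)(C)C)[C@H]1[C@H](CC=C(C)C)C(C)=CC[C@@H]1c1ccccc1 | intermediate
32 | [2,6-bis(methoxymethoxy)-3,4-dimethoxyphenyl][(1S,2S,6S)-3-methyl-6-phenyl-2-prenylcyclohex-3-en-1-yl]methanol (carbinol epimers) | COCOc1cc(OC)c(OC)c(OCOC)c1C(O)[C@H]1[C@H](CC=C(C)C)C(C)=CC[C@@H]1c1ccccc1 | intermediate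
33 | [2,6-bis(methoxymethoxy)-3,4-dimethoxyphenyl][(1S,2S,6S)-3-methyl-6-phenyl-2-prenylcyclohex-3-en-1-yl]methanone | COCOc1cc(OC)c(OC)c(OCOC)c1C(=O)[C@H]1[C@H](CC=C(C)C)C(C)=CC[C@@H]1c1ccccc1 | intermediate
34 | (2,6-dihydroxy-3,4-dimethoxyphenyl)[(1S,2S,6S)-3-methyl-2-(3-methylbut-2-en-1-yl)-6-phenylcyclohex-3-en-1-yl]methanone | COc1cc(O)c(C(=O)[C@H]2[C@H](CC=C(C)C)C(C)=CC[C@@H]2c2ccccc2)c(O)c1OC | target

## Totals and least certain steps

Total: 18 steps. Longest linear sequence: 15 steps (steps 1 to 10 followed by steps 14 to 18, counted from 1); the cyclobutenone branch of three steps, counted from 21, joins at the benzannulation.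

The least certain operation is the benzannulation, step 14, which is the key step. The methoxy-substituted vinylketene 25 may form only at temperatures at which the silyloxyalkyne 20 begins to isomerise by a 1,3-silyl shift to a silylketene. It may also dimerise, or be captured by the phenol already formed, faster than it adds to an alkyne whose reacting carbon carries a branched, silyloxy-substituted group. Thermal loss of silanol from the ortho-hydroxybenzylic silyl ether of the product is a further possible failure. The fallback for step 14 gives up the late construction of ring A and joins a preformed arene to the ring fragment: it sets out from aldehyde 14 and comes back to the route at alcohol 32. Commercial 3-hydroxy-4,5-dimethoxybenzaldehyde F1 undergoes Baeyer–Villiger oxidation (mCPBA, CH2Cl2) to 3-hydroxy-4,5-dimethoxyphenyl formate F2, whose methanolysis (K2CO3, MeOH) gives 4,5-dimethoxybenzene-1,3-diol F3. Both hydroxyls are protected (MeOCH2Cl, i-Pr2NEt) to give 1,2-dimethoxy-3,5-bis(methoxymethoxy)benzene F4. Directed ortho-lithiation between the two acetal groups (n-BuLi, THF, 0 °C) gives [2,6-bis(methoxymethoxy)-3,4-dimethoxyphenyl]lithium F5, which adds to 14 at −78 °C to give 32.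

Second is the deoxygenation, step 13. The delocalised samarium dienolate may be protonated at the methoxyl-bearing terminus, which would transpose the double bond, and the acetate may ionise before it is reduced and rearrange to a cyclobutenedione. The fallback for step 13 builds the four-membered ring by cycloaddition instead of deoxygenating a squarate: it leaves the route at its start, where dimethyl squarate 21 is replaced by commercial 1,1,2,2-tetramethoxyethane F6, and comes back at 24. Loss of methanol from the tetraacetal (Me3SiOTf, i-Pr2NEt) gives 1,1,2-trimethoxyethene F7. [2+2] cycloaddition with dichloroketene F8, generated in the flask from Cl2CHCOCl and Et3N, gives racemic 2,2-dichloro-3,3,4-trimethoxycyclobutan-1-one F9, whose regiochemistry follows from attack of the nucleophilic CH(OMe) carbon on the ketene carbonyl carbon. The only possible β-elimination of methanol (the CCl2 carbon has no hydrogen) gives 4,4-dichloro-2,3-dimethoxycyclobut-2-en-1-one F10. Dechlorination with Zn, AcOH and TMEDA in EtOH, the established way from 4,4-dichlorocyclobutenones to cyclobutenones without allylic transposition, gives 24.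

Third is the ynolate formation, step 10. The ynolate 19 carries a silyloxy group on the carbon next to its nucleophilic carbon, so β-elimination of silanolate may compete with O-silylation, and C-silylation to a silylketene is a second possible failure. The fallback for step 10 generates the ynolate with an alkoxide in place of the silyl ether, since an oxide dianion cannot leave: it sets out from alcohol 16 and comes back at 32. Double deprotonation of 16 (n-BuLi, 2 equiv) and oxidation with LiOOt-Bu give dilithium 3-[(1S,2S,6S)-3-methyl-6-phenyl-2-prenylcyclohex-3-en-1-yl]prop-1-yne-1,3-bis(olate) F11, and silylation of both oxygens with i-Pr3SiOTf gives triisopropyl{1-[(1S,2S,6S)-3-methyl-6-phenyl-2-prenylcyclohex-3-en-1-yl]-3-(triisopropylsilyloxy)prop-2-yn-1-yloxy}silane F12. Benzannulation with 24 under the conditions of the key step gives 4,5-dimethoxy-2-{[(1S,2S,6S)-3-methyl-6-phenyl-2-prenylcyclohex-3-en-1-yl](triisopropylsilyloxy)methyl}-3-(triisopropylsilyloxy)phenol F13. Bu4NF at 0 °C frees the second phenol to give 4,5-dimethoxy-2-{[(1S,2S,6S)-3-methyl-6-phenyl-2-prenylcyclohex-3-en-1-yl](triisopropylsilyloxy)methyl}benzene-1,3-diol F14, MeOCH2Cl and i-Pr2NEt convert it into {[2,6-bis(methoxymethoxy)-3,4-dimethoxyphenyl][(1S,2S,6S)-3-methyl-6-phenyl-2-prenylcyclohex-3-en-1-yl]methoxy}triisopropylsilane F15, and Bu4NF at 60 °C then frees 32.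

Fourth is the asymmetric deprotonation, step 1. Discrimination between the enantiotopic protons may be incomplete, and the shortfall in enantiomeric purity would be carried through the whole sequence. The fallback for step 1 replaces asymmetric synthesis by resolution: it sets out from 1 and comes back at 4. Achiral enolisation and silylation (LiN(i-Pr)2, Me3SiCl, THF, −78 °C) give racemic trimethyl[(4-phenylcyclohex-1-en-1-yl)oxy]silane F16, and oxidation with Pd(OAc)2 and O2 in DMSO gives racemic 4-phenylcyclohex-2-en-1-one F17. Preparative chromatography on a chiral stationary phase (cellulose tris(3,5-dimethylphenylcarbamate), hexane/i-PrOH) separates the racemate into 4 and (R)-4-phenylcyclohex-2-en-1-one F18; the unwanted enantiomer can be racemised through its dienolate with a catalytic amine base and resolved again.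

Fifth is the three-component coupling, step 3. 1,2-Addition, or proton transfer from the acidic benzylic gamma position of 4 (which would also erode the stereocentre), may compete with conjugate addition, and alkylation of the hindered enolate 8 may be slow enough for proton exchange to scramble the enolate. The fallback for step 3 separates the two bond formations and changes the enolate: it sets out from 4 and comes back at 9. After conjugate addition of 7 the enolate is trapped with Me3SiCl as trimethyl{[(3R,4S)-4-phenyl-3-[tris(methylsulfanyl)methyl]cyclohex-1-en-1-yl]oxy}silane F19, which is purified. Anhydrous benzyltrimethylammonium fluoride then releases benzyltrimethylammonium (3R,4S)-4-phenyl-3-[tris(methylsulfanyl)methyl]cyclohex-1-en-1-olate F20 in the presence of 6. This naked enolate is alkylated regiospecifically at the former enol carbon, anti to the neighbouring substituent, and gives 9.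

## Further compounds

F1 | step 14 | 3-hydroxy-4,5-dimethoxybenzaldehyde | COc1cc(C=O)cc(O)c1OC
F2 | step 14 | 3-hydroxy-4,5-dimethoxyphenyl formate | COc1cc(OC=O)cc(O)c1OC
F3 | step 14 | 4,5-dimethoxybenzene-1,3-diol | COc1cc(O)cc(O)c1OC
F4 | step 14 | 1,2-dimethoxy-3,5-bis(methoxymethoxy)benzene | COCOc1cc(OCOC)c(OC)c(OC)c1
F5 | step 14 | [2,6-bis(methoxymethoxy)-3,4-dimethoxyphenyl]lithium | COCOc1cc(OC)c(OC)c(OCOC)c1[Li]
F6 | step 13 | 1,1,2,2-tetramethoxyethane | COC(OC)C(OC)OC
F7 | step 13 | 1,1,2-trimethoxyethene | COC=C(OC)OC
F8 | step 13 | dichloroketene | O=C=C(Cl)Cl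
F9 | step 13 | 2,2-dichloro-3,3,4-trimethoxycyclobutan-1-one (racemic) | COC1C(=O)C(Cl)(Cl)C1(OC)OC
F10 | step 13 | 4,4-dichloro-2,3-dimethoxycyclobut-2-en-1-one | COC1=C(OC)C(Cl)(Cl)C1=O
F11 | step 10 | dilithium 3-[(1S,2S,6S)-3-methyl-6-phenyl-2-prenylcyclohex-3-en-1-yl]prop-1-yne-1,3-bis(olate) (carbinol epimers) | [Li]OC#CC(O[Li])[C@H]1[C@H](CC=C(C)C)C(C)=CC[C@@H]1c1ccccc1
F12 | step 10 | triisopropyl{1-[(1S,2S,6S)-3-methyl-6-phenyl-2-prenylcyclohex-3-en-1-yl]-3-(triisopropylsilyloxy)prop-2-yn-1-yloxy}silane (carbinol epimers) | CC(C)[Si](OC#CC(O[Si](C(C)C)(C(C)C)C(C)C)[C@H]1[C@H](CC=C(C)C)C(C)=CC[C@@H]1c1ccccc1)(C(C)C)C(C)C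
F13 | step 10 | 4,5-dimethoxy-2-{[(1S,2S,6S)-3-methyl-6-phenyl-2-prenylcyclohex-3-en-1-yl](triisopropylsilyloxy)methyl}-3-(triisopropylsilyloxy)phenol (carbinol epimers) | COc1cc(O)c(C(O[Si](C(C)C)(C(C)C)C(C)C)[C@H]2[C@H](CC=C(C)C)C(C)=CC[C@@H]2c2ccccc2)c(O[Si](C(C)C)(C(C)C)C(C)C)c1OC
F14 | step 10 | 4,5-dimethoxy-2-{[(1S,2S,6S)-3-methyl-6-phenyl-2-prenylcyclohex-3-en-1-yl](triisopropylsilyloxy)methyl}benzene-1,3-diol (carbinol epimers) | COc1cc(O)c(C(O[Si](C(C)C)(C(C)C)C(C)C)[C@H]2[C@H](CC=C(C)C)C(C)=CC[C@@H]2c2ccccc2)c(O)c1OC
F15 | step 10 | {[2,6-bis(methoxymethoxy)-3,4-dimethoxyphenyl][(1S,2S,6S)-3-methyl-6-phenyl-2-prenylcyclohex-3-en-1-yl]methoxy}triisopropylsilane (carbinol epimers) | COCOc1cc(OC)c(OC)c(OCOC)c1C(O[Si](C(C)C)(C(C)C)C(C)C)[C@H]1[C@H](CC=C(C)C)C(C)=CC[C@@H]1c1ccccc1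
F16 | step 1 | racemic trimethyl[(4-phenylcyclohex-1-en-1-yl)oxy]silane | C[Si](C)(C)OC1=CCC(c2ccccc2)CC1
F17 | step 1 | racemic 4-phenylcyclohex-2-en-1-one | O=C1C=CC(c2ccccc2)CC1
F18 | step 1 | (R)-4-phenylcyclohex-2-en-1-one | O=C1C=C[C@H](c2ccccc2)CC1
F19 | step 3 | trimethyl{[(3R,4S)-4-phenyl-3-[tris(methylsulfanyl)methyl]cyclohex-1-en-1-yl]oxy}silane | C[Si](C)(C)OC1=C[C@H](C(SC)(SC)SC)[C@@H](c2ccccc2)CC1
F20 | step 3 | benzyltrimethylammonium (3R,4S)-4-phenyl-3-[tris(methylsulfanyl)methyl]cyclohex-1-en-1-olate | C[N+](C)(C)Cc1ccccc1.[O-]C1=C[C@H](C(SC)(SC)SC)[C@@H](c2ccccc2)CC1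
A1 | alternative 1 | (2S,3R,4S)-4-phenyl-2-prenyl-3-[tris(methylsulfanyl)methyl]cyclohexan-1-one (identical with 9) | CSC(SC)(SC)[C@H]1[C@H](CC=C(C)C)C(=O)CC[C@@H]1c1ccccc1
A2 | alternative 1 | [2,6-bis(methoxymethoxy)-3,4-dimethoxyphenyl]lithium | COCOc1cc(OC)c(OC)c(OCOC)c1[Li]
A3 | alternative 2 | (4S,5S)-4-[2,6-bis(methoxymethoxy)-3,4-dimethoxybenzoyl]-2-methyl-5-phenylcyclohex-2-en-1-one | COCOc1cc(OC)c(OC)c(OCOC)c1C(=O)[C@H]1C=C(C)C(=O)C[C@@H]1c1ccccc1
A4 | alternative 2 | 3-[2,6-bis(methoxymethoxy)-3,4-dimethoxyphenyl]-3-oxopropanal | COCOc1cc(OC)c(OC)c(OCOC)c1C(=O)CC=O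
A5 | alternative 2 | (E)-1-phenylpent-1-en-3-one | CCC(=O)/C=C/c1ccccc1
A6 | alternative 3 | (6-hydroxy-2,3,4-trimethoxyphenyl)[(1S,2S,6S)-3-methyl-6-phenyl-2-prenylcyclohex-3-en-1-yl]methanone | COc1cc(O)c(C(=O)[C@H]2[C@H](CC=C(C)C)C(C)=CC[C@@H]2c2ccccc2)c(OC)c1OC
A7 | alternative 3 | (1S,2S,6S)-3-methyl-6-phenyl-2-prenylcyclohex-3-ene-1-carboxylic acid | OC(=O)[C@H]1[C@H](CC=C(C)C)C(C)=CC[C@@H]1c1ccccc1
A8 | alternative 3 | 3,4,5-trimethoxy-2-(trimethylsilyl)phenyl trifluoromethanesulfonate | COc1cc(OS(=O)(=O)C(F)(F)F)c([Si](C)(C)C)c(OC)c1OC
A9 | alternative 3 | 3,4,5-trimethoxybenzyne (1,2-didehydro-3,4,5-trimethoxybenzene) | COC1=CC#CC(OC)=C1OC
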